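- delta: electrophile 20 mM; nucleophile 30 mM; free base 10 mM; the very flask that is asked about, followed so far
- flask: electrophile 20 mM; nucleophile 30.0 mM; free base 10.0 mM; time 20 min
delta run (percent of the electrophile charged)

| time / min | electrophile / % | target / % |
|---|---|---|
| 0.833 | 97.6 | 3.6 |
| 2.50 | 86.8 | 9.6 |
| 5.00 | 77.2 | 15.2 |
| 8.00 | 68.4 | 20.4 |
| 10.0 | 63.5 | 26.1 |

(scatter of a reading: 1 percentage point)
1. part of the electrophile that has reacted at 20 min
2. share of the unused nucleophile that is free and not bound as protonated nucleophile, at 20 min
- a reading or a percentage of target counts all its forms, free or not
- what has gone from electrophile into another species counts as reacted, even if it can come back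
- the earlier runs do not show how much of nucleophile is bound; that part of a forecast is a guess

- Slowness was what I watched in the delta run: the pseudo-first-order constant for target, gain per mean electrophile, was 0.0411 /min up to 2.50 min, then 0.0310 /min from 5.00 min to 10.0 min, a reading that fell to 75.4% of the first.
- That looked contradictory: in the delta run, with target near 20.7% of the electrophile charge, just 13.8% of the nucleophile charge had become target, less than the 24.6% fall in the constant.
- My guess was that each target comes with one acid set free, which pairs quickly with nucleophile, so each target removes two nucleophile from the free pool.
- The free-pool cost, fraction of nucleophile charge lost per fraction of electrophile charge made target, is then 1.33, and it predicts a fall to 77.4%, near the 75.4% read, which clears the contradiction.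
- Letting the stretch after 10.0 min repeat the target gain up to it, reduced by that fall once as a stand-in for electrophile and once for free nucleophile, I reckoned for the asked flask target 40.9% at 20 min and a free share of 62.5%.
- The forecast differed from my share: it gave 53% (48% to 58%) reacted and 85% (62% to 98%) free, reasoning “Most acid should go to the base if it is the stronger one”.
- The flask gave 54.4% reacted and 67.1% free.

    nucleophile + target → over-reaction product (k = 0.180 /M/min)
    free base + target ⇌ idle adduct, settled at all times (K = 95.0 /M)
    nucleophile + acid set free ⇌ protonated nucleophile, settled at all times (K = 7800 /M)
    electrophile + nucleophile → acid set free + target (k = 1.30 /M/min)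
    acid set free + free base ⇌ salt of the base (K = 230 /M, k = 17.0 /M/min)
    electrophile ⇌ dormant form (K = 0.790, k = 0.0160 /min)

- At 20.0 min in this flask, protonated nucleophile held 24.5% of the nucleophile charge, while salt of the base held 0.522% of the base charge.
- With this flask's target of 36.5%, idle adduct counted, the cost gives a free share of 67.9%.
- The neighbour flask with 34 mM of electrophile has a cost of 2.27, and its target of 30.5% gives 47.1%; its free share stood at 46.3%.

Readings and results are calculated from invented constants, and the scatter is random.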